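Per second is the unit for these flasks, in which gas phase dissolves and reacts with starting material to give target, and target reacts further: Thursday's last reading lacks 31.7% of the charge.

| flask | starting material | gas phase | remark | time |
|---|---|---|---|---|
| Thursday's | 3.3 mM | 2.1 mM (held) | run made earlier |  |
| north-east | 3.0 mM | 2.1 mM (held) |  | 2.5 min |
| north-west | 10 mM | 2.1 mM (held) |  | 2.5 min |
| south-east | 25 mM | 2.1 mM (held) |  | 2.5 min |
| west | 80 mM | 2.1 mM (held) |  | 2.5 min |

- Thursday's (time / s: target / %, starting material / %): 10.0: 17.6, 81.0; 15.0: 27.8, 71.0; 30.0: 46.4, 42.1; 50.0: 47.7, 20.6

(each reading ± 0.5 percentage points)

- at the start none of the gas phase is in solution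
- "hardly changes" means that all values lie within two and a half points (for a concentration: within two and a half percent of the largest)

- amount of target at the end, in percent of the starting material charged for north-east, north-west, south-east, west, in this order
- how the row runs (hardly changes / rises all the way / falls, then rises / falls all the way / rises, then falls)

Thursday's flask looks odd at first: its starting material is thinning, yet the fraction lost per second is larger late, s_L = 0.0357 /s between 30.0 s and 50.0 s, than early, s_E = 0.0211 /s over the first 10.0 s. The notes clear this up, since no gas is in solution at the start. If you read s_L as the pace with gas present and the early shortfall as time lost filling the solution, the filling time is τ = t(1 − s_E/s_L) = 4.10 s, with t the first reading's time.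

Gas then enters at up to c_sat/τ, where c_sat is the saturation concentration, while a charge c demands s_L·c. The charge at which the two are equal, c* = c_sat/(τ·s_L) = 14.3 mM, is the crossover charge: under it the demand s_L·c is the smaller of the two, and over it the larger, so that over it I reckon with the transfer of gas as the rate-limiting step, while gas phase stays held and supplied.

My own reckoning adds the two resistances, s = s_L/(1 + c/c*), and leaves a fraction a = exp(−s·t) after the run time. If target's next step also uses dissolved gas, target depends on a alone. A second step at half the first's pace gives target = 2(√a − a), which is 49.6% at Thursday's last reading against 47.7% read.

| flask | c/c* | a | target |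
|---|---|---|---|
| north-east | 0.210 | 1.19% | 19.4% |
| north-west | 0.698 | 4.26% | 32.8% |
| south-east | 1.75 | 14.2% | 47.0% |
| west | 5.59 | 44.3% | 44.5% |

So I put west a little below south-east. The forecast gives 10%, 20%, 42% and 50%, so that the row rises all the way, with west “near the maximum” and above south-east.

The flasks give 8.49%, 19.4%, 42.3% and 37.7%: the row rises, then falls, turning at 39 mM.

    gas phase ⇌ dissolved gas, rate k1*(csat - [dissolved gas]) (kL = 0.150 /s)
    starting material + dissolved gas ⇌ target (K = 15000 /M, k = 24.0 /M/s)
    dissolved gas + target → over-reacted product (k = 12.0 /M/s)

Held against 14.3 mM, dissolved gas at 1.25 min stands at 1.25 mM in north-west, under that charge, and at 0.609 mM in south-east, over it, while starting material left after the run is 14% in south-east against the reckoned 14.2% and 54% in west against 44.3%. In north-east at 2.50 min, the forward first step uses dissolved gas at 0.16 of the rate of the step from target to over-reacted product, and target stands at 8.49%.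

All runs were generated by integration with made-up constants.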